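## Analysis of the target

Target 23 (C22H26O7) consists of two benzene rings joined only through one ether oxygen, and it has no further ring. Ring A is numbered C1 (CO2H), C2 (OMe), C3 (side chain), C4–H, C5–H, C6 (ether O). Ring B is numbered C1′ (ether O), C2′ (OH), C3′–H, C4′ (CH3), C5′–H, C6′ (CHO).

The only stereocentre is the benzylic carbon C1″ of the 1-methoxy-3-methylbutyl chain on C3. With O > C3 > CH2 > H the SMILES reads (R). No other stereocentre is near, so a reagent or catalyst must set it.

C1″ stands ortho to the C2 methoxy group and para to the C6 aryloxy group. It can therefore ionise under strong acid, and its ether should meet neither Lewis acids nor hydrogenolysis late in the route. The other sensitive groups are the aldehyde (nucleophiles, oxidants, strong base), the free phenol next to the ether oxygen, and the acid.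

The difficulty is crowding:
- The ether oxygen is flanked by three ortho substituents (CO2H on C1, OH on C2′, CHO on C6′).
- Ring A carries four contiguous substituents.
- The carboxyl group is 2,6-disubstituted, so any ester of it would be very hard to cleave.

The route exploits the contiguous triad C2(OMe)–C1(CO2H)–C6(OAr) of ring A. This is the regiochemical print of a 3-methoxyaryne with its triple bond between C1 and C6. Such an aryne takes a nucleophile at the carbon remote from OMe (C6) and an electrophile at the carbon next to OMe (C1).

## Retrosynthetic reasoning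

**23 ⇒ 22.** The last cut is the O–allyl bond on the oxygen of C2′. This phenol must be masked while the neighbouring oxygen on C1′ acts as the nucleophile. An allyl group tolerates base, fluoride and acid, and it leaves under nearly neutral palladium catalysis. The endgame therefore puts no strain on C1″, the aldehyde or the acid.

**22 ⇒ 11 + 16 + 17 (key disconnection).** Two bonds on adjacent carbons of ring A are cut at once, C6–O(aryl) and C1–CO2H, which leads back to aryne 19, phenoxide 18 and carbon dioxide 17.
- Cutting only the ether bond would leave a hindered substitution, plus a separate carboxylation and an ester that cannot be hydrolysed.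
- Cutting both bonds turns the crowding into an advantage. An aryne carbon is attacked in the ring plane, and the C2 methoxy group decides the orientation.
- The gain is that 11 carries neither carboxyl nor ether, 16 is a plain phenol, and the acid appears as a free carboxylate.
- The forward reaction must add 18 at C6 only, and it must trap aryl anion 20 with 17 faster than with any proton.

**11 ⇒ 10 ⇒ 9 ⇒ 7.** The O–S bond of the triflate and the C1–Si bond are cut. The silyl group goes on by directed metalation (8). The diethylcarbamate on the C6 oxygen and the C2 methoxy group converge on the one C–H between them. The carbamate is then removed reductively under basic conditions, which the electron-rich aryl–silicon bond tolerates.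

**7 ⇒ 6 ⇒ 5.** The O–CH3 bond on C1″ and then the C1″–H bond are cut. This places the only stereocentre on an aryl alkyl ketone, the best-behaved substrate class for catalytic asymmetric reduction. Methylation does not touch the C1″–O bond, so the configuration is carried through unchanged.

**5 ⇒ 3 ⇒ 1 + 2.** The two ring A oxygens are told apart by the hydrogen bond in 3. The free 4-OH takes the carbamate (4), and the chelated 2-OH is then methylated in the same flask. The C3–C(acyl) bond is cut back to resorcinol 1 and acid 2, because acylation of 1 gives exactly the ortho/para oxygen pattern of ring A.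

**16 ⇒ 15 ⇒ 13 ⇒ 12.** Ring B is a catechol aldehyde. The dioxolane in 16 hides the formyl carbon from aryl anion 20. The allyl group is placed on the oxygen remote from the aldehyde through dianion 14. Catechol 13 comes from the catalogue methyl ether 12 by ether cleavage.

## Alternatives that were turned down

**Alternative 1:** (the textbook route) Only the C1′–O bond is cut. The phenoxide of methyl 6-hydroxy-2-methoxy-3-[(1R)-1-methoxy-3-methylbutyl]benzoate A1 displaces fluoride from 3-(benzyloxy)-2-fluoro-5-methylbenzaldehyde A2. This nucleophilic aromatic substitution, or its copper-mediated Ullmann variant, gives ether ester A3, which is then saponified and debenzylated. It was turned down for these reasons: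
- The nucleophilic oxygen of A1 is hydrogen-bonded to the ortho ester and deactivated by it.
- C1′ of A2 has two ortho neighbours. It carries donors ortho (OBn) and para (CH3), and only one formyl group stabilises the Meisenheimer complex.
- The carboxyl carbon needs its own metalation step and ends as a 2,6-disubstituted ester in A3. Its cleavage calls for forcing hydroxide, which risks Cannizzaro chemistry at the aldehyde, or for nucleophilic dealkylation, which attacks the methyl ethers.
- Four operations (carboxylation, release of the phenol, coupling, ester cleavage) would do what step 11 does in one.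

**Alternative 2:** (biomimetic) The ether oxygen is traced back to a phenol, and the carboxyl carbon to a diaryl ketone. Benzophenone A4 is oxidised by a one-electron oxidant to the spiro grisa-3′,5′-diene-2′,3-dione A5, in which ring B is dearomatised and the O–C1′ bond is formed. Hydroxide then cleaves the C(=O)–C1′ bond with rearomatisation and gives 23. The idea is attractive, but it was turned down for these reasons:
- Both rings of A4 carry an OH ortho to the ketone, and nothing in the substrate decides which ring is dearomatised.
- Ring A is the more electron-rich ring, and its dearomatisation gives the regioisomeric spirodienone A6. In A6 the dienone is stabilised as a doubly vinylogous ester by the C2 methoxy group, and A6 leads to the wrong ether.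
- The ring B half of A4 has an acyl group between OH and CHO and costs several steps.
- The 2-acylbenzaldehyde unit of A4 is prone to base-induced intramolecular hydride transfer.

**Alternative 3:** (Smiles rearrangement) The ether is traced back to an ester. In depside A7 the phenoxide on C6 attacks C1′ through a six-membered spiro Meisenheimer complex, and the carboxylate leaves, which gives 6-[2-(benzyloxy)-6-formyl-4-methylphenoxy] acid A8. It was turned down for these reasons:
- C1′ is again activated by a single ortho formyl group and deactivated by the ortho alkoxy and para methyl groups. Attack at the ester carbonyl (cleavage, acyl transfer) is therefore the easier path.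
- A7 requires esterification of a 2,6-disubstituted acid with a 2,6-disubstituted phenol.
- The acid half needs all the steps of A1.
- Debenzylation of A8 by hydrogenolysis endangers the aldehyde and the C1″–OMe bond.

Key step: step 11

Remark on the chemistry: the descriptor at C1″ is read from the SMILES as (R). All SMILES below keep the same atom order around C1″, and 12 is taken as a catalogue compound.

## Route

Step 1
Reactants: 1 resorcinol; 2 3-methylbutanoic acid
Product: 3 1-(2,4-dihydroxyphenyl)-3-methylbutan-1-one
Conditions: BF3·OEt2 (as medium), 90 °C; then aq. NaOAc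
Reagents that add atoms: none
Why: Nencki-type Friedel–Crafts acylation: the BF3-activated acid attacks resorcinol at C4, which is ortho to one OH and para to the other, and the chelated, deactivated ketone 3 should not be acylated again.

Step 2
Reactants: 3 1-(2,4-dihydroxyphenyl)-3-methylbutan-1-one
Product: 5 3-methoxy-4-(3-methylbutanoyl)phenyl N,N-diethylcarbamate, via hydroxy carbamate 4 (not isolated)
Conditions: Et2NCOCl (1.05 equiv), K2CO3 (3 equiv), DMF, 60 °C; then MeI (2 equiv), 40 °C
Reagents that add atoms: diethylcarbamoyl chloride CCN(CC)C(=O)Cl; iodomethane CI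
Why: The 2-OH of 3 is locked in a hydrogen bond to the ketone, so the more acidic and unhindered 4-OH is carbamoylated first (4); the chelated phenol is then O-methylated in the same flask (Williamson ether synthesis), which differentiates the two oxygens of ring A in one operation.

Step 3
Reactants: 5 3-methoxy-4-(3-methylbutanoyl)phenyl N,N-diethylcarbamate
Product: 6 4-[(1R)-1-hydroxy-3-methylbutyl]-3-methoxyphenyl N,N-diethylcarbamate
Conditions: RuCl[(R,R)-TsDPEN](p-cymene) (1 mol %), HCO2H/Et3N azeotrope, 30 °C
Reagents that add atoms: none
Why: Noyori–Ikariya asymmetric transfer hydrogenation of an aryl alkyl ketone: the CH/π contact between the η6-arene of the catalyst and ring A fixes the orientation, and the (R,R)-catalyst delivers hydride to the Si face, which gives the (R)-carbinol (same sense and same CIP order as acetophenone to (R)-1-phenylethanol). Formic acid makes the reduction irreversible, so the enantiomeric purity should not erode.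

Step 4
Reactants: 6 4-[(1R)-1-hydroxy-3-methylbutyl]-3-methoxyphenyl N,N-diethylcarbamate
Product: 7 3-methoxy-4-[(1R)-1-methoxy-3-methylbutyl]phenyl N,N-diethylcarbamate
Conditions: MeI (3 equiv), NaH (1.3 equiv), THF, 0 °C → rt
Reagents that add atoms: iodomethane CI
Why: Williamson ether synthesis; the C1″–O bond is not touched, so the configuration is retained, and MeI is present before the base so that the deprotonated alcohol is trapped before it can attack a carbamate.

Step 5
Reactants: 7 3-methoxy-4-[(1R)-1-methoxy-3-methylbutyl]phenyl N,N-diethylcarbamate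
Product: 9 3-methoxy-4-[(1R)-1-methoxy-3-methylbutyl]-2-(trimethylsilyl)phenyl N,N-diethylcarbamate, via aryllithium 8 (not isolated)
Conditions: s-BuLi (1.2 equiv), TMEDA (1.2 equiv), THF, −78 °C; then Me3SiCl, −78 °C → rt
Reagents that add atoms: chlorotrimethylsilane C[Si](C)(C)Cl
Why: Directed ortho-metalation: the carbamate (strong director) and the OMe group stand 1,3 to each other and act together on the C–H between them (the later C1 of ring A), which gives 8; at −78 °C the anionic Fries shift is slow and 8 is silylated.

Step 6
Reactants: 9 3-methoxy-4-[(1R)-1-methoxy-3-methylbutyl]-2-(trimethylsilyl)phenyl N,N-diethylcarbamate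
Product: 10 3-methoxy-4-[(1R)-1-methoxy-3-methylbutyl]-2-(trimethylsilyl)phenol
Conditions: LiAlH4 (2 equiv), THF, reflux; then aq. Rochelle salt (pH about 7)
Reagents that add atoms: none
Why: Hydride reduction of the aryl carbamate expels the phenoxide under basic, non-hydrolytic conditions, so the acid-labile C–Si bond between the two oxygens survives; the ethers and the stereocentre are inert to LiAlH4.

Step 7
Reactants: 10 3-methoxy-4-[(1R)-1-methoxy-3-methylbutyl]-2-(trimethylsilyl)phenol
Product: 11 3-methoxy-4-[(1R)-1-methoxy-3-methylbutyl]-2-(trimethylsilyl)phenyl trifluoromethanesulfonate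
Conditions: Tf2O (1.2 equiv), pyridine (2 equiv), CH2Cl2, 0 °C
Reagents that add atoms: trifluoromethanesulfonic anhydride O=S(=O)(OS(=O)(=O)C(F)(F)F)C(F)(F)F
Why: O-Sulfonylation of a phenol, the standard last step to an o-silylaryl triflate; pyridine buffers the acid that is set free, so neither protodesilylation nor ionisation at C1″ should occur.

Step 8
Reactants: 12 2-hydroxy-3-methoxy-5-methylbenzaldehyde
Product: 13 2,3-dihydroxy-5-methylbenzaldehyde
Conditions: BBr3 (2.2 equiv), CH2Cl2, −78 °C → rt; then H2O
Reagents that add atoms: none
Why: Lewis-acid cleavage of an aryl methyl ether; boron is held by the neighbouring phenol oxygen, bromide attacks the methyl group (SN2), and the aldehyde is returned unchanged on hydrolysis.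

Step 9
Reactants: 13 2,3-dihydroxy-5-methylbenzaldehyde
Product: 15 2-hydroxy-5-methyl-3-(prop-2-en-1-yloxy)benzaldehyde, via disodium catecholate 14 (not isolated)
Conditions: NaH (2.1 equiv), THF/DMSO, 0 °C → rt; allyl bromide (1.0 equiv); then dil. HCl
Reagents that add atoms: allyl bromide C=CCBr
Why: In dianion 14 the 2-phenoxide is delocalised into the formyl group and chelated to sodium, so the 3-phenoxide is the more nucleophilic site and one equivalent of allyl bromide should alkylate it alone (Williamson ether synthesis under dianion control).

Step 10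
Reactants: 15 2-hydroxy-5-methyl-3-(prop-2-en-1-yloxy)benzaldehyde
Product: 16 2-(1,3-dioxolan-2-yl)-4-methyl-6-(prop-2-en-1-yloxy)phenol
Conditions: HOCH2CH2OH (3 equiv), p-TsOH (2 mol %), toluene, reflux, Dean–Stark; Et3N quench
Reagents that add atoms: ethylene glycol OCCO
Why: Acid-catalysed acetalisation with azeotropic removal of water; the allyl ether is stable to acid and 110 °C is well below the temperature of an aromatic Claisen rearrangement. The acetal is needed because a free formyl group would be attacked by the aryl anion of step 11.

Step 11
Reactants: 11 3-methoxy-4-[(1R)-1-methoxy-3-methylbutyl]-2-(trimethylsilyl)phenyl trifluoromethanesulfonate; 16 2-(1,3-dioxolan-2-yl)-4-methyl-6-(prop-2-en-1-yloxy)phenol; 17 carbon dioxide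
Product: 22 6-[2-formyl-4-methyl-6-(prop-2-en-1-yloxy)phenoxy]-2-methoxy-3-[(1R)-1-methoxy-3-methylbutyl]benzoic acid, via potassium phenoxide 18 (not isolated), via aryne 19 (not isolated), via arylpotassium 20 (not isolated), via potassium carboxylate 21 (not isolated)
Conditions: 16 (1.8 equiv), KH, THF, 0 °C; then 18-crown-6, KF, CO2 (1 atm), slow addition of 11, THF, 0 °C → rt; then 1 M HCl, THF, rt
Reagents that add atoms: water O
Why: Proposed new method: fluoride attacks the SiMe3 group of 11 and triflate leaves, which gives aryne 19 (C1≡C6 of ring A); the σ-withdrawing OMe on C2 distorts the aryne so that C6 is the more electrophilic carbon, and phenoxide 18 should add there and leave the charge on C1 next to the OMe (aryl anion 20). Attack takes place in the ring plane at a carbon whose only neighbour is C5–H, so the two ortho groups of 18 cost little, which a substitution or a copper coupling cannot offer for this tri-ortho-substituted ether. Because 18 is preformed and the medium holds no proton source, 20 should live long enough to be captured by the small electrophile 17 and give the 2,6-disubstituted carboxylate 21 directly, so that no hindered ester ever has to be cleaved. The closest known reaction types are the three-component couplings of arynes from o-silylaryl triflates with amines or halide ions and carbon dioxide under KF/18-crown-6, and the fluoride-mediated O-arylation of phenols by the same aryne precursors; the only new element is their union, a phenoxide as the nucleophile of the carboxylative coupling. Reversible binding of 17 to 18 as an aryl carbonate should be weak for this hindered phenoxide and, as with amines and their carbamates, the free nucleophile should be the species that reacts. Slow addition of 11 to an excess of 18 keeps 21 from competing for the aryne, the dioxolane keeps 20 away from the aldehyde carbon (a free CHO would close a xanthenol), and the acidic work-up then frees the aldehyde. No ring is closed and no stereocentre is formed; C1″ meets neither an acid strong enough to ionise it nor a base that reaches its C–H bond.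

Step 12
Reactants: 22 6-[2-formyl-4-methyl-6-(prop-2-en-1-yloxy)phenoxy]-2-methoxy-3-[(1R)-1-methoxy-3-methylbutyl]benzoic acid
Product: 23 6-(2-formyl-6-hydroxy-4-methylphenoxy)-2-methoxy-3-[(1R)-1-methoxy-3-methylbutyl]benzoic acid
Conditions: Pd(PPh3)4 (5 mol %), p-TolSO2Na (1.5 equiv), THF/MeOH, rt; then dil. HCl
Reagents that add atoms: none
Why: Tsuji–Trost-type deallylation: Pd(0) ionises the aryl allyl ether and the sulfinate traps the π-allyl complex as a sulfone; the medium is close to neutral, so the aldehyde, the acid and the benzylic ether at C1″ are not affected.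

## Compound list

1 | resorcinol | Oc1cccc(O)c1 | starting material
2 | 3-methylbutanoic acid | CC(C)CC(=O)O | starting material
3 | 1-(2,4-dihydroxyphenyl)-3-methylbutan-1-one | CC(C)CC(=O)c1ccc(O)cc1O | intermediate
4 | 3-hydroxy-4-(3-methylbutanoyl)phenyl N,N-diethylcarbamate | CCN(CC)C(=O)Oc1ccc(C(=O)CC(C)C)c(O)c1 | intermediate
5 | 3-methoxy-4-(3-methylbutanoyl)phenyl N,N-diethylcarbamate | CCN(CC)C(=O)Oc1ccc(C(=O)CC(C)C)c(OC)c1 | intermediate
6 | 4-[(1R)-1-hydroxy-3-methylbutyl]-3-methoxyphenyl N,N-diethylcarbamate | COc1c([C@@H](CC(C)C)O)ccc(OC(=O)N(CC)CC)c1 | intermediate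
7 | 3-methoxy-4-[(1R)-1-methoxy-3-methylbutyl]phenyl N,N-diethylcarbamate | COc1c([C@@H](CC(C)C)OC)ccc(OC(=O)N(CC)CC)c1 | intermediate
8 | 2-lithio-3-methoxy-4-[(1R)-1-methoxy-3-methylbutyl]phenyl N,N-diethylcarbamate | COc1c([C@@H](CC(C)C)OC)ccc(OC(=O)N(CC)CC)c1[Li] | intermediate
9 | 3-methoxy-4-[(1R)-1-methoxy-3-methylbutyl]-2-(trimethylsilyl)phenyl N,N-diethylcarbamate | COc1c([C@@H](CC(C)C)OC)ccc(OC(=O)N(CC)CC)c1[Si](C)(C)C | intermediate
10 | 3-methoxy-4-[(1R)-1-methoxy-3-methylbutyl]-2-(trimethylsilyl)phenol | COc1c([C@@H](CC(C)C)OC)ccc(O)c1[Si](C)(C)C | intermediate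
11 | 3-methoxy-4-[(1R)-1-methoxy-3-methylbutyl]-2-(trimethylsilyl)phenyl trifluoromethanesulfonate | COc1c([C@@H](CC(C)C)OC)ccc(OS(=O)(=O)C(F)(F)F)c1[Si](C)(C)C | intermediate
12 | 2-hydroxy-3-methoxy-5-methylbenzaldehyde | COc1cc(C)cc(C=O)c1O | starting material
13 | 2,3-dihydroxy-5-methylbenzaldehyde | Cc1cc(O)c(O)c(C=O)c1 | intermediate
14 | disodium 3-formyl-5-methylbenzene-1,2-diolate | [Na+].[Na+].[O-]c1cc(C)cc(C=O)c1[O-] | intermediate
15 | 2-hydroxy-5-methyl-3-(prop-2-en-1-yloxy)benzaldehyde | C=CCOc1cc(C)cc(C=O)c1O | intermediate
16 | 2-(1,3-dioxolan-2-yl)-4-methyl-6-(prop-2-en-1-yloxy)phenol | C=CCOc1cc(C)cc(C2OCCO2)c1O | intermediate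
17 | carbon dioxide | O=C=O | starting material
18 | potassium 2-(1,3-dioxolan-2-yl)-4-methyl-6-(prop-2-en-1-yloxy)phenoxide | C=CCOc1cc(C)cc(C2OCCO2)c1[O-].[K+] | intermediate
19 | 3-methoxy-4-[(1R)-1-methoxy-3-methylbutyl]-1,2-didehydrobenzene (aryne, C1≡C6 of ring A) | COC1=C([C@@H](CC(C)C)OC)C=CC#C1 | intermediate
20 | {6-[2-(1,3-dioxolan-2-yl)-4-methyl-6-(prop-2-en-1-yloxy)phenoxy]-2-methoxy-3-[(1R)-1-methoxy-3-methylbutyl]phenyl}potassium | COc1c([C@@H](CC(C)C)OC)ccc(Oc2c(OCC=C)cc(C)cc2C3OCCO3)c1[K] | intermediate
21 | potassium 6-[2-(1,3-dioxolan-2-yl)-4-methyl-6-(prop-2-en-1-yloxy)phenoxy]-2-methoxy-3-[(1R)-1-methoxy-3-methylbutyl]benzoate | COc1c([C@@H](CC(C)C)OC)ccc(Oc2c(OCC=C)cc(C)cc2C3OCCO3)c1C(=O)[O-].[K+] | intermediate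
22 | 6-[2-formyl-4-methyl-6-(prop-2-en-1-yloxy)phenoxy]-2-methoxy-3-[(1R)-1-methoxy-3-methylbutyl]benzoic acid | COc1c([C@@H](CC(C)C)OC)ccc(Oc2c(OCC=C)cc(C)cc2C=O)c1C(=O)O | intermediate
23 | 6-(2-formyl-6-hydroxy-4-methylphenoxy)-2-methoxy-3-[(1R)-1-methoxy-3-methylbutyl]benzoic acid | COc1c([C@@H](CC(C)C)OC)ccc(Oc2c(O)cc(C)cc2C=O)c1C(=O)O | target

## Step count and risk

Total step count: 12. Longest linear sequence: 9 steps (steps 1–7, 11 and 12). Steps 8–10 form the second branch.

**Step 11 (key step, proposed new method).** Three things are most likely to go wrong: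
- Aryl anion 20 may be protonated before it is carboxylated, by adventitious moisture or by internal hydrogen transfer from the OCH2 of the allyl group or the acetal C–H.
- The reaction may run through the carbonate adduct of 18 and 17, with acyl transfer instead of ether formation.
- Carboxylate 21 may be arylated by a second aryne.

In addition, the acid work-up must be kept short so that C1″ does not ionise.

The fallback separates the two bond formations and uses known chemistry only. It sets out from 7. Directed ortho-metalation as in step 5, but quenched with 17, gives 6-[(diethylcarbamoyl)oxy]-2-methoxy-3-[(1R)-1-methoxy-3-methylbutyl]benzoic acid F1. Hot aqueous-ethanolic NaOH then cleaves the carbamate to 6-hydroxy-2-methoxy-3-[(1R)-1-methoxy-3-methylbutyl]benzoic acid F2.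

The partner comes from commercial 2-fluoro-5-methylphenol F3. Protection with MOMCl/i-Pr2NEt gives 1-fluoro-2-(methoxymethoxy)-4-methylbenzene F4. Lithiation ortho to fluorine (s-BuLi, THF, −78 °C) and a DMF quench give 2-fluoro-3-(methoxymethoxy)-5-methylbenzaldehyde F5.

The dianion of F2 (Cs2CO3, DMSO, 80–100 °C) displaces the fluoride of F5, which the ortho formyl group activates (nucleophilic aromatic substitution). This gives 6-[2-formyl-6-(methoxymethoxy)-4-methylphenoxy]-2-methoxy-3-[(1R)-1-methoxy-3-methylbutyl]benzoic acid F6. Dilute HCl in THF removes the MOM group, and the route is rejoined at 23.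

**Step 6.** The carbamate is shielded by the ortho SiMe3 group, so reduction may stall. The C–Si bond, whose ipso carbon is activated by two ortho oxygen donors, may also be lost by protodesilylation during work-up.

The fallback makes the C–Si bond by a retro-Brook shift instead, so that no silylated carbamate has to be cleaved. It sets out from 7. Metalation to 8 and a quench with iodine give 2-iodo-3-methoxy-4-[(1R)-1-methoxy-3-methylbutyl]phenyl N,N-diethylcarbamate F9. Hot NaOH in aqueous ethanol gives 2-iodo-3-methoxy-4-[(1R)-1-methoxy-3-methylbutyl]phenol F10. Hexamethyldisilazane gives its trimethylsilyl ether F11. Treatment with n-BuLi at −78 °C triggers iodine–lithium exchange and a 1,3 O→C silyl shift, and Tf2O added to the same flask traps the resulting phenoxide. The route is rejoined at 11.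

**Step 5.** Metalation may compete at the benzylic C1″–H, with erosion of configuration or Wittig rearrangement, or at the other position ortho to the carbamate. An anionic Fries shift may also set in on warming.

The fallback metalates the alcohol stage, where the lithium alkoxide shields C1″–H. It sets out from 6. Treatment with s-BuLi (2.2 equiv)/TMEDA and then Me3SiCl (2.2 equiv) gives the C,O-bis-silyl compound 3-methoxy-4-[(1R)-3-methyl-1-(trimethylsilyloxy)butyl]-2-(trimethylsilyl)phenyl N,N-diethylcarbamate F7. K2CO3/MeOH cleaves only the O–Si bond and gives 4-[(1R)-1-hydroxy-3-methylbutyl]-3-methoxy-2-(trimethylsilyl)phenyl N,N-diethylcarbamate F8. O-Methylation as in step 4 rejoins the route at 9.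

**Step 3.** Facial selectivity may be insufficient, because the isobutyl group is larger than the methyl group of the model ketones and the ortho methoxy group twists the aryl ring out of conjugation.

The fallback replaces the metal catalyst with an enzyme. An (R)-selective ketoreductase with NADPH recycling by isopropanol reduces 5 in buffered aqueous medium. It sets out from 5 and comes back at 6. This fallback makes no compound outside the list (F0).

## Further compounds

F1 | step 11 | 6-[(diethylcarbamoyl)oxy]-2-methoxy-3-[(1R)-1-methoxy-3-methylbutyl]benzoic acid | COc1c([C@@H](CC(C)C)OC)ccc(OC(=O)N(CC)CC)c1C(=O)O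
F2 | step 11 | 6-hydroxy-2-methoxy-3-[(1R)-1-methoxy-3-methylbutyl]benzoic acid | COc1c([C@@H](CC(C)C)OC)ccc(O)c1C(=O)O
F3 | step 11 | 2-fluoro-5-methylphenol | Cc1ccc(F)c(O)c1
F4 | step 11 | 1-fluoro-2-(methoxymethoxy)-4-methylbenzene | COCOc1cc(C)ccc1F
F5 | step 11 | 2-fluoro-3-(methoxymethoxy)-5-methylbenzaldehyde | COCOc1cc(C)cc(C=O)c1F
F6 | step 11 | 6-[2-formyl-6-(methoxymethoxy)-4-methylphenoxy]-2-methoxy-3-[(1R)-1-methoxy-3-methylbutyl]benzoic acid | COc1c([C@@H](CC(C)C)OC)ccc(Oc2c(OCOC)cc(C)cc2C=O)c1C(=O)O
F7 | step 5 | 3-methoxy-4-[(1R)-3-methyl-1-(trimethylsilyloxy)butyl]-2-(trimethylsilyl)phenyl N,N-diethylcarbamate | COc1c([C@@H](CC(C)C)O[Si](C)(C)C)ccc(OC(=O)N(CC)CC)c1[Si](C)(C)C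
F8 | step 5 | 4-[(1R)-1-hydroxy-3-methylbutyl]-3-methoxy-2-(trimethylsilyl)phenyl N,N-diethylcarbamate | COc1c([C@@H](CC(C)C)O)ccc(OC(=O)N(CC)CC)c1[Si](C)(C)C
F9 | step 6 | 2-iodo-3-methoxy-4-[(1R)-1-methoxy-3-methylbutyl]phenyl N,N-diethylcarbamate | COc1c([C@@H](CC(C)C)OC)ccc(OC(=O)N(CC)CC)c1I
F10 | step 6 | 2-iodo-3-methoxy-4-[(1R)-1-methoxy-3-methylbutyl]phenol | COc1c([C@@H](CC(C)C)OC)ccc(O)c1I
F11 | step 6 | {2-iodo-3-methoxy-4-[(1R)-1-methoxy-3-methylbutyl]phenoxy}trimethylsilane | COc1c([C@@H](CC(C)C)OC)ccc(O[Si](C)(C)C)c1I
F0 | step 3 | none | none
A1 | alternative 1 | methyl 6-hydroxy-2-methoxy-3-[(1R)-1-methoxy-3-methylbutyl]benzoate | COc1c([C@@H](CC(C)C)OC)ccc(O)c1C(=O)OC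
A2 | alternative 1 | 3-(benzyloxy)-2-fluoro-5-methylbenzaldehyde | O=Cc1cc(C)cc(OCc2ccccc2)c1F
A3 | alternative 1 | methyl 6-[2-(benzyloxy)-6-formyl-4-methylphenoxy]-2-methoxy-3-[(1R)-1-methoxy-3-methylbutyl]benzoate | COc1c([C@@H](CC(C)C)OC)ccc(Oc2c(OCc3ccccc3)cc(C)cc2C=O)c1C(=O)OC
A4 | alternative 2 | 3-hydroxy-2-{6-hydroxy-2-methoxy-3-[(1R)-1-methoxy-3-methylbutyl]benzoyl}-5-methylbenzaldehyde | COc1c([C@@H](CC(C)C)OC)ccc(O)c1C(=O)c1c(O)cc(C)cc1C=O
A5 | alternative 2 | 4-methoxy-5-[(1R)-1-methoxy-3-methylbutyl]-4′-methyl-2′,3-dioxospiro[1-benzofuran-2,1′-cyclohexa-3′,5′-diene]-6′-carbaldehyde (spiro centre not controlled) | COc1c([C@@H](CC(C)C)OC)ccc2OC3(C(=O)C=C(C)C=C3C=O)C(=O)c12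
A6 | alternative 2 | regioisomeric spirodienone with ring A dearomatised (spiro centre at C1 of ring A, not controlled) | COC1=C([C@@H](CC(C)C)OC)C=CC(=O)C12Oc1cc(C)cc(C=O)c1C2=O
A7 | alternative 3 | 2-(benzyloxy)-6-formyl-4-methylphenyl 6-hydroxy-2-methoxy-3-[(1R)-1-methoxy-3-methylbutyl]benzoate | COc1c([C@@H](CC(C)C)OC)ccc(O)c1C(=O)Oc1c(OCc2ccccc2)cc(C)cc1C=O
A8 | alternative 3 | 6-[2-(benzyloxy)-6-formyl-4-methylphenoxy]-2-methoxy-3-[(1R)-1-methoxy-3-methylbutyl]benzoic acid | COc1c([C@@H](CC(C)C)OC)ccc(Oc2c(OCc3ccccc3)cc(C)cc2C=O)c1C(=O)O
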